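## Structural features

The target is an isoflavan: a chroman whose phloroglucinol-type ring A (5-OMe, 7-OH) is fused through C4a and C8a to the saturated oxygen ring C (O1–C2–C3–C4), with ring B (2'-OH, 3'-prenyl, 4'-OMe) attached at C3. C3 is the only stereocentre and is R; it lies between two methylene groups (C2 and C4), so there is no neighbouring stereocentre from which its configuration could be relayed. Ring B is a contiguous 1,2,3,4-tetrasubstituted arene with the prenyl group wedged between two oxygens, and the four ring oxygens must finish as two methyl ethers and two free phenols. The fragile parts are the prenyl alkene next to a free phenol (acid closes it to a dimethylchroman, hydrogenation saturates it), the oxidisable electron-rich phenols, and the C3–H bond, which turns acidic whenever C2 becomes cationic or carbonyl-like. The real difficulty is therefore the absolute configuration of an isolated benzylic methine, and after it the placing of the prenyl group at C3' without late acid or hydrogenation. The key step uses the fact that ring A with its C8a–O1 and C4a–C4 bonds is a masked ortho-quinone methide: a salicyl alcohol whose benzylic carbon C4 ionises under very mild acid because the C5 and C7 oxygens and the phenolic oxygen all donate into it. Adding the two-carbon alkene of a ring B enecarbamate across C4 and O1 builds ring C, both new skeletal bonds and the C3 stereocentre in one catalytic event.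

## Logic of the disconnections

**20 to 19.** The O7–H bond is traced back to O7–Si. The C7 phenol has to stay masked through Brønsted acid, Lewis acid, heat and a ruthenium carbene, and a bulky silyl ether does this and leaves under neutral fluoride. The gain is an endgame with no acid near the prenyl phenol. The forward step must cleave Si–O without touching the alkene or C3.

**19 to 17 and 18.** The trisubstituted C=C bond of the side chain is cut. The prenyl alkene would not survive the acidic steps, so it is reduced to an allyl group that becomes prenyl only afterwards, with 18 as the source of the isopropylidene end. The forward cross-metathesis must favour the trisubstituted product and tolerate the free 2'-phenol.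

**17 to 15.** The C3'–CH2 bond is cut and the allyl unit is reconnected to O2' (retro-Claisen). The O-allyl group then serves twice: it protects the 2'-phenol through the key step and it is the carbon source for C3'. Ring B simplifies from a tetrasubstituted to a 1,2,4-trisubstituted arene. Regiochemistry is forced because the other ortho carbon, C1', carries the chroman. The forward step needs about 190 °C without harm to the silyl ether or C3.

**15 to 14.** One C2–H bond is replaced by C2–N. This turns ring C into an N,O-acetal, the retron of a hetero-[4+2] addition. The forward step must remove the carbamate by hydride delivery to a C2 cation that is not allowed to lose the C3 proton.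

**14 to 4 and 12 (through 13).** C3–C4 and O1–C2 are cut. The polarity fits exactly: C4 is the electrophilic methide carbon of 13, C3 the nucleophilic β-carbon of 12, and C2 the acyliminium carbon that O1 captures. The skeleton falls into two aromatic halves of similar size, each three steps from a commercial benzaldehyde, and the only stereocentre is made in the same step. The forward step demands:
- a chiral acid that controls the face of the alkene of 12;
- ionisation of 4 under acid mild enough for 12 to survive;
- cross-reaction faster than self-condensation of 13.

Three design choices serve this: the bulky silyl group at O7 flanks C6 and C8 against self-alkylation, the carbamate keeps its N–H for two-point binding and is acid-stable, and the 2'-oxygen carries an acid-stable allyl group.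

**12 to 9.** The vinyl C–N bond is traced back to a vinyl C–CO2H bond (Curtius retron). The E geometry is set cheaply in a cinnamic acid and carried over with retention. The forward step must keep the rearrangement temperature well below that of the allyl ether rearrangement and trap 11 with benzyl alcohol.

**9 to 7.** The Cα=Cβ bond is cut to an aldehyde and a malonic acid unit. The forward condensation must give the E acid.

**7 to 5 and 6.** The O2'–allyl bond is cut. The forward step is a simple O-alkylation of the single phenol of 5.

**4 to 3.** The benzylic C4–O alcohol is traced back to a formyl group. The formyl group is the control element that tells the three ring A oxygens apart. The forward reduction must stop at the alcohol and the product must be handled without acid.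

**3 to 2.** The O5–CH3 bond is cut. In 2 the formyl oxygen can chelate only one of the two equivalent ortho hydroxyls, so the other is free for a single alkylation. The forward step must stop at the monoether.

**2 to 1.** The O7–Si bond is cut. The C4 hydroxyl of 1 (future O7) is the only one not flanked by the formyl group. The forward step must silylate once.

## Other disconnections considered

**Alternative 1:** Ring A is cut at C4a–C8a, C5–C6 and C7–C8, back to the tethered diyne A1 (which already holds C3 and a complete ring B) and the silyloxyalkyne A2. In the forward sense [Rh(cod)2]BF4 with BINAP would cyclotrimerise the two alkynes of A1 with A2, closing rings A and C together to give A3.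
- In its favour: three C–C bonds and two rings form in one neutral step. On bond count per step this is the better plan (three bonds and two rings against two bonds and one ring). It is also the better plan in leaving no C2 substituent to excise, and the ring A oxygen pattern is written into the alkynes.
- Against it: the step creates no stereocentre, so C3 of A1 has to be set by a separate asymmetric operation and the chiral ligand has nothing to control. Three alkynyl ethers are hydrolytically delicate and laborious to make. The orientation of A2 decides whether the silyloxy group lands at C7 or C6; sterics should favour C7 but nothing enforces it. A2 can trimerise with itself, and the prenyl alkene of A1 is a competing ligand. After the key step an acid-labile methoxymethyl ether must be removed next to the prenyl phenol.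
- Comparison: mechanistically the metallacycle route is milder than a cationic methide. Structurally it answers the easy question (ring A) and leaves the hard one (C3) open. In step economy, A1 alone should cost more steps than the whole chosen route.

**Alternative 2:** Ring B is cut at C1'–C6' and C3'–C4', back to the chroman-3-ylacetone A4 and methyl acrylate A5. KOtBu would trigger Michael addition from the more substituted α-carbon of A4 and then Claisen condensation from its methyl group, giving the dione A6. C-prenylation at the carbon between the carbonyls, dehydrogenative aromatisation, selective 4'-O-methylation and deprotection would follow.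
- In its favour: cheap reagents, no precious metal and classical enolate chemistry, which is less delicate than a transient methide; on robustness of the key step itself it is at least the equal of the chosen plan. The prenyl group goes to the doubly activated carbon that becomes C3', so on prenyl regiocontrol it is the better plan (no sigmatropic step, no metathesis). The extra stereocentre in ring B vanishes on aromatisation.
- Against it: C3 of A4 carries three CH2-type arms (C2, C4 and the acetonyl carbon), a centre that is harder to make enantiopure than the target's own. The Michael step must choose the methylene over the methyl side. Aromatising a prenylated dione in the presence of the trisubstituted alkene and ring A is a harsh oxidation. The two ring B oxygens must be told apart late, and the final deprotection is again acidic.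
- Comparison: at least five steps follow the key step, against four in the chosen plan, before A4 is even counted. The chosen plan is shorter and solves the stereocentre in the ring-forming step.

**Alternative 3:** Ring B is cut at C5'–C6', C2'–C3', C4'–C5' and C1'–C2', back to the diazo enone A7 and the methoxyalkyne A8. Irradiation of A7 would start a cascade of Wolff rearrangement, [2+2] addition of A8, four-electron ring opening and six-electron ring closure, ending in A9, the 7-O-methoxymethyl ether of 20.
- In its favour: the whole of ring B, with free 2'-OH, 3'-prenyl and 4'-OMe, appears in one step, with regiochemistry fixed by the polarity of A8. On ring B construction and on the length of the endgame (one step against four) it is clearly the better plan.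
- Against it: no stereocentre is formed. C3 of A7 is allylic and γ to the enone carbonyl, so any base used in making the diazo ketone risks vinylogous deprotonation and loss of configuration. A7 also presupposes an enantiopure chroman-3-carbaldehyde, a separate asymmetric problem. Diazo ketones and alkoxyalkynes are hazardous and sensitive. The prenyl alkene of A8 can intercept the ketene or carbene stages. The last step is acidic removal of a methoxymethyl group beside an ortho-prenyl phenol, whereas the chosen route ends with fluoride.
- Comparison: mechanistically it is the most elegant of the four plans for ring B. Overall it trades a short endgame for a long and risky route to A7, so its total step count should exceed that of the chosen plan.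

Key step: step 7

Assumption: the enantiomer of the phosphoric acid is chosen to deliver (3R); for a methide without a C4 substituent the sense of induction cannot be read safely from a model, and the two enantiomers are equally available.

## Route

Step 1
Reactants: 1 2,4,6-trihydroxybenzaldehyde
Product: 2 2,6-dihydroxy-4-(triisopropylsilyloxy)benzaldehyde
Conditions: TIPSCl (1.05 equiv), imidazole, DMF, 0 °C
Reagents that add atoms: triisopropylsilyl chloride, CC(C)[Si](Cl)(C(C)C)C(C)C
Why: Selective phenol O-silylation; the C4 hydroxyl is the least hindered and the only one not flanked by the formyl group, and the bulky chlorosilane avoids the two ortho hydroxyls, so one equivalent should stop at the monosilyl ether.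

Step 2
Reactants: 2 2,6-dihydroxy-4-(triisopropylsilyloxy)benzaldehyde
Product: 3 2-hydroxy-6-methoxy-4-(triisopropylsilyloxy)benzaldehyde
Conditions: MeOH (1.2 equiv), PPh3 (1.1 equiv), DIAD (1.1 equiv), THF, 0 °C to rt
Reagents that add atoms: methanol, CO
Why: Mitsunobu O-methylation; the formyl oxygen chelates only one of the two equivalent ortho hydroxyls, so the free one is alkylated and the product keeps a single chelated, deactivated hydroxyl, which stops the reaction at the monoether. The neutral conditions avoid C-methylation of the phloroglucinol ring and loss of the silyl group.

Step 3
Reactants: 3 2-hydroxy-6-methoxy-4-(triisopropylsilyloxy)benzaldehyde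
Product: 4 2-(hydroxymethyl)-3-methoxy-5-(triisopropylsilyloxy)phenol
Conditions: NaBH4 (1.0 equiv), THF/EtOH, 0 °C; pH 7 buffer work-up, used at once
Reagents that add atoms: none
Why: Borohydride reduction of an aromatic aldehyde; the ethers are inert, and low temperature, one equivalent of hydride and a neutral work-up keep the easily ionised benzylic alcohol from over-reduction or self-condensation.

Step 4
Reactants: 5 2-hydroxy-4-methoxybenzaldehyde; 6 allyl bromide
Product: 7 2-allyloxy-4-methoxybenzaldehyde
Conditions: K2CO3, DMF, 50 °C
Reagents that add atoms: none
Why: Williamson ether synthesis; the only acidic site of 5 is the chelated phenol, whose phenoxide displaces bromide from the allylic halide.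

Step 5
Reactants: 7 2-allyloxy-4-methoxybenzaldehyde
Product: 9 (E)-3-(2-allyloxy-4-methoxyphenyl)prop-2-enoic acid, via arylidenemalonic acid 8 (not isolated)
Conditions: malonic acid (2 equiv), pyridine, piperidine (cat.), 90 °C
Reagents that add atoms: malonic acid, OC(=O)CC(=O)O
Why: Knoevenagel condensation with Doebner decarboxylation; loss of CO2 from 8 gives the thermodynamically preferred E acid, and 90 °C is far below the temperature at which the aryl allyl ether rearranges.

Step 6
Reactants: 9 (E)-3-(2-allyloxy-4-methoxyphenyl)prop-2-enoic acid
Product: 12 benzyl (E)-N-[2-(2-allyloxy-4-methoxyphenyl)ethenyl]carbamate, via acyl azide 10 (not isolated), via vinyl isocyanate 11 (not isolated)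
Conditions: DPPA, Et3N, toluene, 0 °C to rt; then 85 °C; then BnOH, 85 °C; Et3N-deactivated silica
Reagents that add atoms: diphenylphosphoryl azide (DPPA), [N-]=[N+]=NP(=O)(Oc1ccccc1)Oc1ccccc1; benzyl alcohol, OCc1ccccc1
Why: Curtius rearrangement; the alkenyl group migrates with retention of its E geometry from 10 to 11, and benzyl alcohol adds to the isocyanate to give the N–H enecarbamate without isolation of the azide.

Step 7
Reactants: 4 2-(hydroxymethyl)-3-methoxy-5-(triisopropylsilyloxy)phenol; 12 benzyl (E)-N-[2-(2-allyloxy-4-methoxyphenyl)ethenyl]carbamate
Product: 14 benzyl N-[(3R)-3-(2-allyloxy-4-methoxyphenyl)-5-methoxy-7-(triisopropylsilyloxy)chroman-2-yl]carbamate (both C2 epimers), via ortho-quinone methide 13 (not isolated)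
Conditions: 3,3'-bis(2,4,6-triisopropylphenyl)-1,1'-binaphthyl-2,2'-diyl hydrogen phosphate [TRIP] (10 mol%, the enantiomer that furnishes the (3R)-chroman), 12 (1.3 equiv), 4 Å MS, toluene, −20 to 0 °C, slow addition of 4; Et3N quench
Reagents that add atoms: none
Why: The phosphoric acid protonates the benzylic hydroxyl of 4 and water leaves, helped by the C5 methoxy, C7 silyloxy and phenolic oxygens, to give methide 13, which stays hydrogen-bonded to the phosphate through its carbonyl oxygen while the phosphoryl oxygen holds the N–H of 12. Inside this assembly the β-carbon of 12 (future C3) adds to the methide carbon (C4) and O1 then closes onto the N-acyliminium carbon (C2), an asynchronous inverse-electron-demand oxa-[4+2] cycloaddition. The closest known reaction type is the chiral phosphoric acid-catalysed cycloaddition of in situ ortho-quinone methides with enecarbamates, enamides and enol ethers. Ring C closes as a six-membered oxacycle by this [4+2] mode, which in the stepwise picture is a 6-exo-trig attack of O1 on the exocyclic C=N bond. C3 is the only controlled stereocentre: its configuration is fixed at C3–C4 bond formation by the enantioface of the (E)-alkene that the 3,3'-aryl groups of the catalyst leave open, whereas C2 forms as both epimers and is later reduced to CH2. Regiochemistry follows polarity, the nucleophilic aryl-bearing carbon going to C4 and the nitrogen-bearing carbon to O1. The step also needs the cross-reaction to outrun methide self-condensation and enecarbamate hydrolysis, which the bulky silyl group flanking C6 and C8, the slow addition of 4 and the sieves are there to secure.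

Step 8
Reactants: 14 benzyl N-[(3R)-3-(2-allyloxy-4-methoxyphenyl)-5-methoxy-7-(triisopropylsilyloxy)chroman-2-yl]carbamate
Product: 15 (3R)-3-(2-allyloxy-4-methoxyphenyl)-5-methoxy-7-(triisopropylsilyloxy)chroman
Conditions: Et3SiH (5 equiv), BF3·OEt2 (2 equiv), CH2Cl2, −78 to −30 °C
Reagents that add atoms: none
Why: Ionic hydrogenation of an N,O-acetal; BF3 bound to the carbamate carbonyl makes the carbamate the leaving group, the ring oxygen stabilises the C2 cation and the silane delivers hydride, so both C2 epimers converge on one CH2 group. C3 is not a reacting centre (it stays R because the O-bearing C2 outranks the aryl carbon before and after), and low temperature with excess silane disfavours proton loss from C3; the silyl ether, allyl ether and terminal alkene tolerate these conditions.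

Step 9
Reactants: 15 (3R)-3-(2-allyloxy-4-methoxyphenyl)-5-methoxy-7-(triisopropylsilyloxy)chroman
Product: 17 (3R)-3-(3-allyl-2-hydroxy-4-methoxyphenyl)-5-methoxy-7-(triisopropylsilyloxy)chroman, via cyclohexadienone 16 (not isolated)
Conditions: PhNEt2, 190 °C, sealed tube
Reagents that add atoms: none
Why: Aromatic Claisen rearrangement, a [3,3] shift; C3' is the only free ortho position because C1' carries the chroman, and dienone 16 tautomerises to the phenol. The basic solvent prevents acid-induced cyclisation of the ortho-allyl phenol, and C3 is not involved.

Step 10
Reactants: 17 (3R)-3-(3-allyl-2-hydroxy-4-methoxyphenyl)-5-methoxy-7-(triisopropylsilyloxy)chroman; 18 2-methyl-2-butene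
Product: 19 (3R)-3-[2-hydroxy-4-methoxy-3-(3-methylbut-2-en-1-yl)phenyl]-5-methoxy-7-(triisopropylsilyloxy)chroman
Conditions: second-generation Grubbs catalyst RuCl2(=CHPh)(PCy3)(H2IMes) (5 mol%), 18 (large excess), CH2Cl2, 40 °C, sealed
Reagents that add atoms: none
Why: Olefin cross-metathesis; with 18 in large excess the terminal alkene is converted into the trisubstituted prenyl alkene with loss of propene, and the ruthenium carbene tolerates free phenols and silyl ethers.

Step 11
Reactants: 19 (3R)-3-[2-hydroxy-4-methoxy-3-(3-methylbut-2-en-1-yl)phenyl]-5-methoxy-7-(triisopropylsilyloxy)chroman
Product: 20 (3R)-3-[2-hydroxy-4-methoxy-3-(3-methylbut-2-en-1-yl)phenyl]-5-methoxychroman-7-ol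
Conditions: Bu4NF, AcOH (1:1), THF, 0 °C
Reagents that add atoms: none
Why: Fluoride-induced cleavage of the aryl silyl ether, driven by the Si–F bond; buffering with acetic acid keeps the medium near neutral, so the ortho-prenyl phenol meets neither strong acid nor strong base and C3 is untouched.

## Compound list

1 | 2,4,6-trihydroxybenzaldehyde | O=Cc1c(O)cc(O)cc1O | starting material
2 | 2,6-dihydroxy-4-(triisopropylsilyloxy)benzaldehyde | O=Cc1c(O)cc(O[Si](C(C)C)(C(C)C)C(C)C)cc1O | intermediate
3 | 2-hydroxy-6-methoxy-4-(triisopropylsilyloxy)benzaldehyde | COc1cc(O[Si](C(C)C)(C(C)C)C(C)C)cc(O)c1C=O | intermediate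
4 | 2-(hydroxymethyl)-3-methoxy-5-(triisopropylsilyloxy)phenol | OCc1c(O)cc(O[Si](C(C)C)(C(C)C)C(C)C)cc1OC | intermediate
5 | 2-hydroxy-4-methoxybenzaldehyde | COc1ccc(C=O)c(O)c1 | starting material
6 | allyl bromide (3-bromoprop-1-ene) | C=CCBr | starting material
7 | 2-allyloxy-4-methoxybenzaldehyde | C=CCOc1cc(OC)ccc1C=O | intermediate
8 | 2-[(2-allyloxy-4-methoxyphenyl)methylidene]propanedioic acid | C=CCOc1cc(OC)ccc1C=C(C(=O)O)C(=O)O | intermediate (not isolated)
9 | (E)-3-(2-allyloxy-4-methoxyphenyl)prop-2-enoic acid | C=CCOc1cc(OC)ccc1/C=C/C(=O)O | intermediate
10 | (E)-3-(2-allyloxy-4-methoxyphenyl)prop-2-enoyl azide | C=CCOc1cc(OC)ccc1/C=C/C(=O)N=[N+]=[N-] | intermediate (not isolated)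
11 | 2-allyloxy-1-[(E)-2-isocyanatoethenyl]-4-methoxybenzene | C=CCOc1cc(OC)ccc1/C=C/N=C=O | intermediate (not isolated)
12 | benzyl (E)-N-[2-(2-allyloxy-4-methoxyphenyl)ethenyl]carbamate | C=CCOc1cc(OC)ccc1/C=C/NC(=O)OCc1ccccc1 | intermediate
13 | 3-methoxy-2-methylidene-5-(triisopropylsilyloxy)cyclohexa-3,5-dien-1-one | C=C1C(=O)C=C(O[Si](C(C)C)(C(C)C)C(C)C)C=C1OC | intermediate (not isolated)
14 | benzyl N-[(3R)-3-(2-allyloxy-4-methoxyphenyl)-5-methoxy-7-(triisopropylsilyloxy)chroman-2-yl]carbamate (both C2 epimers) | COc1cc(O[Si](C(C)C)(C(C)C)C(C)C)cc2c1C[C@H](c1ccc(OC)cc1OCC=C)C(NC(=O)OCc1ccccc1)O2 | intermediate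
15 | (3R)-3-(2-allyloxy-4-methoxyphenyl)-5-methoxy-7-(triisopropylsilyloxy)chroman | COc1cc(O[Si](C(C)C)(C(C)C)C(C)C)cc2c1C[C@H](c1ccc(OC)cc1OCC=C)CO2 | intermediate
16 | 6-allyl-5-methoxy-2-[(3R)-5-methoxy-7-(triisopropylsilyloxy)chroman-3-yl]cyclohexa-2,4-dien-1-one (allyl-bearing carbon unassigned) | COc1cc(O[Si](C(C)C)(C(C)C)C(C)C)cc2c1C[C@H](C1=CC=C(OC)C(CC=C)C1=O)CO2 | intermediate (not isolated)
17 | (3R)-3-(3-allyl-2-hydroxy-4-methoxyphenyl)-5-methoxy-7-(triisopropylsilyloxy)chroman | COc1cc(O[Si](C(C)C)(C(C)C)C(C)C)cc2c1C[C@H](c1ccc(OC)c(CC=C)c1O)CO2 | intermediate
18 | 2-methyl-2-butene | CC=C(C)C | starting material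
19 | (3R)-3-[2-hydroxy-4-methoxy-3-(3-methylbut-2-en-1-yl)phenyl]-5-methoxy-7-(triisopropylsilyloxy)chroman | COc1cc(O[Si](C(C)C)(C(C)C)C(C)C)cc2c1C[C@H](c1ccc(OC)c(CC=C(C)C)c1O)CO2 | intermediate
20 | (3R)-3-[2-hydroxy-4-methoxy-3-(3-methylbut-2-en-1-yl)phenyl]-5-methoxychroman-7-ol | COc1cc(O)cc2c1C[C@H](c1ccc(OC)c(CC=C(C)C)c1O)CO2 | target

## Step count and least certain steps

Total step count: 11 (steps 1–3 and 4–6 are parallel arms). Longest linear sequence: 8 steps (1, 2, 3, 7, 8, 9, 10, 11, or equally 4, 5, 6, 7, 8, 9, 10, 11).

**Step 7 (key step).** Three things may go wrong.
- Facial selectivity may be poor. The methide carries no substituent at C4, so the catalyst has no steric handle on the diene and must order the alkene by hydrogen bonding alone, next to an ortho-allyloxy group.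
- The methide may be consumed by self-alkylation at C6 or C8 of ring A, or the enecarbamate may be hydrolysed by the water that is released.
- The aminal may re-ionise, and the resulting acyliminium may tautomerise to the enecarbamate, which would erode the configuration at C3.

The fallback replaces catalyst control by a covalently bound auxiliary. It sets out from 12 and comes back to the route at 15. Hydrolysis of 12 with dilute aqueous HCl in THF gives (2-allyloxy-4-methoxyphenyl)acetaldehyde F1. F1 is condensed with commercial 4-phenyl-1,3-oxazolidin-2-one (enantiomer chosen for the R configuration at C3) under acid catalysis with azeotropic removal of water to give 3-[(E)-2-(2-allyloxy-4-methoxyphenyl)ethenyl]-4-phenyl-1,3-oxazolidin-2-one F2. Hetero-Diels–Alder addition of F2 to methide 13, released from 4 by achiral diphenyl phosphate (PhO)2P(O)OH, should give 3-[(3R)-3-(2-allyloxy-4-methoxyphenyl)-5-methoxy-7-(triisopropylsilyloxy)chroman-2-yl]-4-phenyl-1,3-oxazolidin-2-one F3, in which the phenyl group of the auxiliary shields one face of the alkene. The diastereomers at C3 are separable, and the Et3SiH/BF3·OEt2 conditions of step 8 then excise the auxiliary to give 15.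

**Step 8.** Two things may go wrong.
- Ionisation may take the wrong sense: cleavage of the ring C2–O1 bond gives an open-chain N-acyliminium ion, and its reduction would leave a ring-opened carbamate.
- The C2 cation may lose the C3 proton, and reduction of the resulting 4H-chromene would scramble C3.

The fallback changes the leaving group, so that no acyliminium ion can form. It sets out from 14 and comes back at 15. Catalytic camphorsulfonic acid in MeOH/CH2Cl2 at 0 °C exchanges the carbamate for methoxide, where the large excess of methanol traps the cation before it can lose a proton, to give (3R)-3-(2-allyloxy-4-methoxyphenyl)-2,5-dimethoxy-7-(triisopropylsilyloxy)chroman F4 as C2 epimers. The well-known silane reduction of 2-alkoxychromans (Et3SiH, BF3·OEt2, CH2Cl2, −78 °C) then gives 15.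

**Step 3.** The benzylic oxygen may be lost after the reduction. This can happen by ionisation on a slightly acidic work-up or on silica followed by self-alkylation, or by borate-assisted methide formation and a second hydride delivery if the reaction is warmed.

The fallback masks the product before isolation. It sets out from 3 and comes back at 4. After the NaBH4 reduction the neutral extract is not concentrated but stirred with phenylboronic acid over MgSO4, which ties the phenol and the benzylic alcohol into the cyclic boronate 5-methoxy-2-phenyl-7-(triisopropylsilyloxy)-4H-1,3,2-benzodioxaborinine F5, a form that can be chromatographed and stored. Exchange with 2,2-dimethylpropane-1,3-diol in THF at room temperature, done just before step 7, releases 4 under neutral conditions.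

**Step 2.** Mono-selectivity may fail: a second alkylation would give the diether, and a cautious stoichiometry would leave a three-component mixture that is hard to separate.

The fallback overshoots and comes back. It sets out from 2 and returns at 3. Both hydroxyls are methylated with excess MeOH/PPh3/DIAD to give 2,6-dimethoxy-4-(triisopropylsilyloxy)benzaldehyde F6. MgI2·OEt2 in toluene then removes exactly one ortho methyl group through the magnesium chelate with the formyl oxygen; the resulting magnesium phenoxide deactivates the carbonyl towards a second chelation, so the reaction should stop at 3.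

## Further compounds

F1 | step 7 | (2-allyloxy-4-methoxyphenyl)acetaldehyde | C=CCOc1cc(OC)ccc1CC=O
F2 | step 7 | 3-[(E)-2-(2-allyloxy-4-methoxyphenyl)ethenyl]-4-phenyl-1,3-oxazolidin-2-one (one enantiomer; the auxiliary is drawn without its configuration here and in F3) | C=CCOc1cc(OC)ccc1/C=C/N1C(=O)OCC1c1ccccc1
F3 | step 7 | 3-[(3R)-3-(2-allyloxy-4-methoxyphenyl)-5-methoxy-7-(triisopropylsilyloxy)chroman-2-yl]-4-phenyl-1,3-oxazolidin-2-one (C2 epimers) | COc1cc(O[Si](C(C)C)(C(C)C)C(C)C)cc2c1C[C@H](c1ccc(OC)cc1OCC=C)C(N1C(=O)OCC1c1ccccc1)O2
F4 | step 8 | (3R)-3-(2-allyloxy-4-methoxyphenyl)-2,5-dimethoxy-7-(triisopropylsilyloxy)chroman (C2 epimers) | COc1cc(O[Si](C(C)C)(C(C)C)C(C)C)cc2c1C[C@H](c1ccc(OC)cc1OCC=C)C(OC)O2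
F5 | step 3 | 5-methoxy-2-phenyl-7-(triisopropylsilyloxy)-4H-1,3,2-benzodioxaborinine | COc1cc(O[Si](C(C)C)(C(C)C)C(C)C)cc2c1COB(c1ccccc1)O2
F6 | step 2 | 2,6-dimethoxy-4-(triisopropylsilyloxy)benzaldehyde | COc1cc(O[Si](C(C)C)(C(C)C)C(C)C)cc(OC)c1C=O
A1 | alternative 1 | 1-[(2R)-1-(ethynyloxy)-5-methoxypent-4-yn-2-yl]-4-methoxy-2-(methoxymethoxy)-3-(3-methylbut-2-en-1-yl)benzene | COC#CC[C@H](c1ccc(OC)c(CC=C(C)C)c1OCOC)COC#C
A2 | alternative 1 | ethynyloxytri(propan-2-yl)silane (triisopropylsilyloxyacetylene) | C#CO[Si](C(C)C)(C(C)C)C(C)C
A3 | alternative 1 | (3R)-5-methoxy-3-[4-methoxy-2-(methoxymethoxy)-3-(3-methylbut-2-en-1-yl)phenyl]-7-(triisopropylsilyloxy)chroman | COc1cc(O[Si](C(C)C)(C(C)C)C(C)C)cc2c1C[C@H](c1ccc(OC)c(CC=C(C)C)c1OCOC)CO2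
A4 | alternative 2 | 1-[(3R)-5-methoxy-7-(methoxymethoxy)chroman-3-yl]propan-2-one | COc1cc(OCOC)cc2c1C[C@H](CC(C)=O)CO2
A5 | alternative 2 | methyl acrylate | C=CC(=O)OC
A6 | alternative 2 | 4-[(3R)-5-methoxy-7-(methoxymethoxy)chroman-3-yl]cyclohexane-1,3-dione (epimers at the ring B carbon) | COc1cc(OCOC)cc2c1C[C@H](C1CCC(=O)CC1=O)CO2
A7 | alternative 3 | (3E)-1-diazo-4-[(3R)-5-methoxy-7-(methoxymethoxy)chroman-3-yl]but-3-en-2-one | COc1cc(OCOC)cc2c1C[C@H](/C=C/C(=O)C=[N+]=[N-])CO2
A8 | alternative 3 | 1-methoxy-5-methylhex-4-en-1-yne | COC#CCC=C(C)C
A9 | alternative 3 | 6-[(3R)-5-methoxy-7-(methoxymethoxy)chroman-3-yl]-3-methoxy-2-(3-methylbut-2-en-1-yl)phenol | COc1cc(OCOC)cc2c1C[C@H](c1ccc(OC)c(CC=C(C)C)c1O)CO2
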